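The data stem from a simulated flask for substances that don't exist; the scatter is artificial.

What the constants of these flasks do with temperature is a guess, since the autumn run stood at 140 °C and the earlier runs do not show it, so two of us argued from opposite ends about what Q stands at after 25 min.

| flask | J | L | temperature | remark | time |
|---|---|---|---|---|---|
| autumn | 2 M | 1.5 M | 140 °C | run made earlier |  |
| Sunday's | 2.0 M | 3.00 M |  | at 140 °C until 12 min, from then on at 110 °C | 25 min |
| Tuesday's | 2.0 M | 3.00 M | 140 °C |  | 25 min |
| Friday's | 2.0 M | 3.00 M | 125 °C |  | 25 min |
| Monday's | 2.0 M | 3.00 M | 110 °C |  | 25 min |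

- autumn (time / min: Q / %, G / %): 0.667: 22.0, 0.3; 1.33: 51.0, 4.8; 3.00: 64.0, 23.8; 8.00: 39.7, 53.2

(scatter of a reading: 0.3 percentage points)

- given per volume of solution although it is solid: J
- at the start none of J is in solution
- what has only dissolved of J counts as not reacted
- a reading or a percentage of G counts all its forms, free or not
- the earlier runs do not show what temperature does; that part of a forecast is a guess

- the flask with the highest amount of Q, in percent of the J charged ("all alike" if they lie within 1.5 percentage points) (Sunday's / Tuesday's / Friday's / Monday's / all alike)
- final Q, as a percentage of the J charged, in Sunday's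
- final Q, as a percentage of the J charged, in Tuesday's
- final Q, as a percentage of the J charged, in Friday's
- final Q, as a percentage of the J charged, in Monday's

The first asked where a flask must end, and reckoned with the equivalents of L per J charged, 1.50, assuming that each G takes one L: below one equivalent L is the limiting reagent and a floor of Q, one minus the equivalents, stays unturned, while above one Q has no floor. For the autumn flask that floor is 25.0%, and its last reading of Q, 39.7%, still stands higher. The new recipes charge 2.0 M of J and 3.00 M of L, which on that assumption leaves a surplus of 1.00 M of L, and 25 min is 3.12 times the time of the autumn's last reading, so the first expected Q near nothing everywhere and answered "all alike".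

The second replied that a floor says where and not when: a guessed slowing by a factor of 6 at 110 °C makes Monday's 25 min worth about 4.17 min of autumn time, which lies between the autumn readings of Q of 64.0% at 3.00 min and 39.7% at 8.00 min, and twice the L should press that lower. The forecast is the second's and names Monday's, for “Monday's flask holds the most”, with Q at 35% there, lower than that bracket, 11% on Friday's, 6% on Sunday's and 1.5% on Tuesday's.

The flasks give Monday's, with Q at 56.9% against 13.0% on Friday's, 5.21% on Sunday's and 1.71% on Tuesday's, so the second had the order right and stood 22 percentage points low on Monday's.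

    J ⇌ X, rate k1*(cs1 - [X]) while solid is left; crystals form when [X] > cs1 (solubility = 1.20 M, k = 0.0250 s⁻¹)
    L → E (k = 0.00110 s⁻¹, Ea = 125 kJ mol⁻¹)
    Q + E → G (k = 2.50 × 10⁻⁴ M⁻¹ s⁻¹, Ea = 106 kJ mol⁻¹)
    X → Q (k = 0.00240 s⁻¹, Ea = 121 kJ mol⁻¹)
    X + G ⇌ D, settled at all times (K = 20.0 M⁻¹, ΔH = 28.0 kJ mol⁻¹)
    (constants at 110 °C)

The first's reckoning has its region below one equivalent, as in the neighbour flask, Sunday's recipe with 0.75 M of L: a quarter of the L takes 1.50 down to 0.375 equivalents, so the floor of Q is 62.5%, and after 25.0 min that flask holds Q 62.9% beside G 35.1%, its forms counted.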